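**Retrosynthetic overview**
- The target is reached from a bicyclic β-keto ester by C-4 methylation (ester becomes axial, C-19), C-3 deoxygenation, Peterson unmasking of C13=C16 and acetonide hydrolysis.
- Both carbocycles form in one operation: a chiral-Lewis-acid-controlled radical bicyclisation of an acyclic (6E,10E)-α-phenylseleno β-keto ester. Ring A closes first (C4–C5), ring B second (C10–C9); selenoxide elimination then gives C8=C17.
- The acyclic chain comes from the methyl acetoacetate dianion and a C-1 allylic bromide, made by SeO2 oxidation of the geranyl terminus.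
- Geranyl bromide is joined to a methyl ketone from methyl (R)-glycerate acetonide (source of C-14). C-13 is carried as a saturated β-hydroxysilane so the cascade has no third alkene to attack.

The hand of the bis(oxazoline) ligand that gives the decalin enantiomer drawn is not assigned in advance.

Labdane numbering is used for the bicyclic compounds (normal series: 5α-H, 9α-H, 10β-CH3).

**Step 1**
Reactants: 1 methyl (4R)-2,2-dimethyl-1,3-dioxolane-4-carboxylate
Product: 3 1-[(4R)-2,2-dimethyl-1,3-dioxolan-4-yl]ethan-1-one, via Weinreb amide 2 (not isolated)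
Conditions: MeNH(OMe)·HCl, i-PrMgCl, THF, −20 °C; then MeMgCl, 0 °C
Reagents that add atoms: methylmagnesium chloride, C[Mg]Cl (N,O-dimethylhydroxylamine hydrochloride, CNOC.Cl, adds atoms to 2 only)
Why: One-flask Weinreb ketone synthesis: the chloromagnesium amide turns the ester into the N-methoxy-N-methylamide, whose chelated adduct with MeMgCl stops at the ketone, and the chiral-pool stereocentre (future C-14) is retained.

**Step 2**
Reactants: 3 1-[(4R)-2,2-dimethyl-1,3-dioxolan-4-yl]ethan-1-one; 4 geranyl bromide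
Product: 5 (4E)-1-[(4R)-2,2-dimethyl-1,3-dioxolan-4-yl]-5,9-dimethyldeca-4,8-dien-1-one
Conditions: LDA, THF, −78 °C; then 4, DMPU, −78 → −30 °C
Reagents that add atoms: none
Why: Kinetic lithium enolate alkylation on the methyl side (SN2 at the primary allylic bromide, E-alkene retained) forms the C11–C12 bond; the α′-alkoxy stereocentre is not deprotonated at low temperature.

**Step 3**
Reactants: 5 the dienone
Product: 6 (5E)-2-[(4R)-2,2-dimethyl-1,3-dioxolan-4-yl]-6,10-dimethyl-1-(trimethylsilyl)undeca-5,9-dien-2-ol (both C-2 epimers)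
Conditions: Me3SiCH2MgCl, CeCl3, THF, −78 → 0 °C
Reagents that add atoms: (trimethylsilyl)methylmagnesium chloride, C[Si](C)(C)C[Mg]Cl
Why: Organocerium 1,2-addition of the Peterson reagent (CeCl3 suppresses enolisation) removes the ketone and stores the future C13=C16 methylene as a saturated β-hydroxysilane, so the later radical cascade cannot run into a third ring; the new carbinol centre is a mixture that is erased in step 10.

**Step 4**
Reactants: 6 the β-hydroxysilane
Product: 7 (2E,6E)-10-[(4R)-2,2-dimethyl-1,3-dioxolan-4-yl]-2,6-dimethyl-11-(trimethylsilyl)undeca-2,6-diene-1,10-diol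
Conditions: SeO2 (cat.), t-BuOOH, salicylic acid (cat.), CH2Cl2, 0 °C → rt
Reagents that add atoms: tert-butyl hydroperoxide, CC(C)(C)OO (terminal oxidant; the oxygen is passed on through catalytic selenium dioxide, O=[Se]=O)
Why: Catalytic SeO2/t-BuOOH allylic oxidation (ene reaction then [2,3]-shift) attacks the terminal trisubstituted alkene at its (E)-methyl group and gives the (E)-allylic alcohol needed for the all-E polyene.

**Step 5**
Reactants: 7 the allylic alcohol
Product: 9 (2E,6E)-1-bromo-10-[(4R)-2,2-dimethyl-1,3-dioxolan-4-yl]-2,6-dimethyl-11-(trimethylsilyl)undeca-2,6-dien-10-ol, via allylic mesylate 8 (not isolated)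
Conditions: MsCl, Et3N, CH2Cl2, −40 °C; then LiBr, THF, 0 °C
Reagents that add atoms: lithium bromide, [Li+].[Br-] (methanesulfonyl chloride, CS(Cl)(=O)=O, adds atoms to 8 only)
Why: Selective mesylation of the primary allylic alcohol and SN2 displacement by bromide keep the E geometry; the hindered tertiary carbinol does not react.

**Step 6**
Reactants: 9 the allylic bromide; 10 methyl acetoacetate
Product: 12 methyl (6E,10E)-14-[(4R)-2,2-dimethyl-1,3-dioxolan-4-yl]-14-hydroxy-6,10-dimethyl-3-oxo-2-(phenylselanyl)-15-(trimethylsilyl)pentadeca-6,10-dienoate, via keto ester lithium enolate 11 (not isolated)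
Conditions: 10, LDA (2 equiv), THF, 0 °C; Li alkoxide of 9 (LDA, 1 equiv), −78 → 0 °C; then PhSeCl, −78 °C
Reagents that add atoms: phenylselenenyl chloride, Cl[Se]c1ccccc1
Why: Weiler dianion γ-alkylation (SN2 at the allylic bromide) forms the C1–C2 bond and leaves the α-enolate, which is selenenylated in the same flask (enolate α-selenenylation, much faster than attack of PhSeCl on the alkenes) to install the radical precursor.

**Step 7**
Reactants: 12 the α-phenylseleno β-keto ester
Product: 15 methyl 13-hydroxy-14,15-O-isopropylidene-3-oxo-16-(trimethylsilyl)-19-norlabd-8(17)-en-18-oate (4α-CO2Me; 4β-H; enolisable), via tertiary selenide 13 (not isolated), via selenoxide 14 (not isolated)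
Conditions: Mg(ClO4)2 (0.5 equiv), t-Bu-box (0.55 equiv; enantiomer chosen for the decalin configuration of 15), 4 Å MS, Et3B/air (cat.), toluene, −78 °C; then 30% H2O2, pyridine, CH2Cl2, 0 °C → rt
Reagents that add atoms: none
Why: Chiral-Lewis-acid-catalysed phenylseleno-group-transfer radical bicyclisation (an enantioselective atom-transfer radical cyclisation) closes ring A then ring B by two 6-endo additions through a chair–chair fold of the (E,E)-polyene, the ligand shielding one face of the Mg-chelated C-4 radical so that C-5, C-10 and C-9 are set as the trans-decalin with the C-9 chain equatorial; the tertiary C-8 radical takes PhSe from another molecule of 12, and selenoxide syn-elimination in the same flask goes mainly towards the freely rotating C-17 methyl to give the exocyclic alkene.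

**Step 8**
Reactants: 15 the bicyclic β-keto ester
Product: 16 methyl 13-hydroxy-14,15-O-isopropylidene-3-oxo-16-(trimethylsilyl)labd-8(17)-en-19-oate (4α-CH3; 4β-CO2Me)
Conditions: MeI, K2CO3, acetone, 45 °C
Reagents that add atoms: iodomethane, CI
Why: C-alkylation of the β-keto ester enolate: MeI approaches from the α-face, anti to the axial C-10 methyl, so the new methyl is equatorial and the ester is axial (C-19), which sets the C-4 quaternary centre as in the target.

**Step 9**
Reactants: 16 the methylated keto ester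
Product: 18 methyl 13-hydroxy-14,15-O-isopropylidene-16-(trimethylsilyl)labd-8(17)-en-19-oate, via tosylhydrazone 17 (not isolated)
Conditions: TsNHNH2, EtOH, 78 °C; then catecholborane, NaOAc·3H2O, CHCl3, 0 → 60 °C
Reagents that add atoms: none
Why: Caglioti–Kabalka deoxygenation: the tosylhydrazone is reduced by catecholborane and the adduct collapses with acetate to a diazene that loses N2, leaving CH2 at C-3; alkene, ester and acetonide are untouched and no stereocentre is involved.

**Step 10**
Reactants: 18 the β-hydroxysilane ester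
Product: 20 methyl (14S)-14,15-dihydroxylabda-8(17),13(16)-dien-19-oate (CNP0185041.1), via acetonide 19 (not isolated)
Conditions: KOt-Bu, THF, 0 °C → rt; then 1 M HCl, MeOH, rt
Reagents that add atoms: none
Why: Peterson elimination of the potassium alkoxide (syn loss of Me3SiOK) gives the 13(16)-methylene regiospecifically, and mild acid hydrolysis of the isopropylidene acetal frees the diol; C-14 keeps its chiral-pool configuration (the descriptor becomes S once C-13 is sp2).

**Compound list**
1 | methyl (4R)-2,2-dimethyl-1,3-dioxolane-4-carboxylate | COC(=O)[C@H]1COC(C)(C)O1 | starting material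
2 | (4R)-N-methoxy-N,2,2-trimethyl-1,3-dioxolane-4-carboxamide (Weinreb amide) | CON(C)C(=O)[C@H]1COC(C)(C)O1 | intermediate
3 | 1-[(4R)-2,2-dimethyl-1,3-dioxolan-4-yl]ethan-1-one | CC(=O)[C@H]1COC(C)(C)O1 | intermediate
4 | geranyl bromide, (2E)-1-bromo-3,7-dimethylocta-2,6-diene | CC(C)=CCC/C(C)=C/CBr | starting material
5 | (4E)-1-[(4R)-2,2-dimethyl-1,3-dioxolan-4-yl]-5,9-dimethyldeca-4,8-dien-1-one | CC(C)=CCC/C(C)=C/CCC(=O)[C@H]1COC(C)(C)O1 | intermediate
6 | (5E)-2-[(4R)-2,2-dimethyl-1,3-dioxolan-4-yl]-6,10-dimethyl-1-(trimethylsilyl)undeca-5,9-dien-2-ol (C-2 epimers) | CC(C)=CCC/C(C)=C/CCC(O)(C[Si](C)(C)C)[C@H]1COC(C)(C)O1 | intermediate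
7 | (2E,6E)-10-[(4R)-2,2-dimethyl-1,3-dioxolan-4-yl]-2,6-dimethyl-11-(trimethylsilyl)undeca-2,6-diene-1,10-diol | OC/C(C)=C/CC/C(C)=C/CCC(O)(C[Si](C)(C)C)[C@H]1COC(C)(C)O1 | intermediate
8 | primary allylic methanesulfonate of 7 | CS(=O)(=O)OC/C(C)=C/CC/C(C)=C/CCC(O)(C[Si](C)(C)C)[C@H]1COC(C)(C)O1 | intermediate
9 | (2E,6E)-1-bromo-10-[(4R)-2,2-dimethyl-1,3-dioxolan-4-yl]-2,6-dimethyl-11-(trimethylsilyl)undeca-2,6-dien-10-ol | BrC/C(C)=C/CC/C(C)=C/CCC(O)(C[Si](C)(C)C)[C@H]1COC(C)(C)O1 | intermediate
10 | methyl acetoacetate (methyl 3-oxobutanoate) | COC(=O)CC(C)=O | starting material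
11 | methyl (6E,10E)-14-[(4R)-2,2-dimethyl-1,3-dioxolan-4-yl]-14-hydroxy-6,10-dimethyl-3-oxo-15-(trimethylsilyl)pentadeca-6,10-dienoate, present as its lithium enolate (drawn neutral) | COC(=O)CC(=O)CC/C(C)=C/CC/C(C)=C/CCC(O)(C[Si](C)(C)C)[C@H]1COC(C)(C)O1 | intermediate
12 | 2-(phenylselanyl) derivative of 11 (C-2 epimers) | COC(=O)C([Se]c1ccccc1)C(=O)CC/C(C)=C/CC/C(C)=C/CCC(O)(C[Si](C)(C)C)[C@H]1COC(C)(C)O1 | intermediate
13 | methyl 13-hydroxy-14,15-O-isopropylidene-3-oxo-8-(phenylselanyl)-16-(trimethylsilyl)-19-norlabdan-18-oate (4α-CO2Me; C-8 not defined) | C[Si](C)(C)CC(O)(CC[C@H]1C(C)([Se]c3ccccc3)CC[C@@H]2[C@]1(C)CCC(=O)[C@H]2C(=O)OC)[C@H]3COC(C)(C)O3 | intermediate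
14 | Se-oxide of 13 | C[Si](C)(C)CC(O)(CC[C@H]1C(C)([Se](=O)c3ccccc3)CC[C@@H]2[C@]1(C)CCC(=O)[C@H]2C(=O)OC)[C@H]3COC(C)(C)O3 | intermediate
15 | methyl 13-hydroxy-14,15-O-isopropylidene-3-oxo-16-(trimethylsilyl)-19-norlabd-8(17)-en-18-oate (4α-CO2Me; 4β-H) | C[Si](C)(C)CC(O)(CC[C@H]1C(=C)CC[C@@H]2[C@]1(C)CCC(=O)[C@H]2C(=O)OC)[C@H]3COC(C)(C)O3 | intermediate
16 | methyl 13-hydroxy-14,15-O-isopropylidene-3-oxo-16-(trimethylsilyl)labd-8(17)-en-19-oate (4α-CH3; 4β-CO2Me) | C[Si](C)(C)CC(O)(CC[C@H]1C(=C)CC[C@@H]2[C@]1(C)CCC(=O)[C@]2(C)C(=O)OC)[C@H]3COC(C)(C)O3 | intermediate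
17 | 3-(4-methylbenzenesulfonyl)hydrazone of 16 | C[Si](C)(C)CC(O)(CC[C@H]1C(=C)CC[C@@H]2[C@]1(C)CCC(=NNS(=O)(=O)c3ccc(C)cc3)[C@]2(C)C(=O)OC)[C@H]3COC(C)(C)O3 | intermediate
18 | methyl 13-hydroxy-14,15-O-isopropylidene-16-(trimethylsilyl)labd-8(17)-en-19-oate | C[Si](C)(C)CC(O)(CC[C@H]1C(=C)CC[C@@H]2[C@]1(C)CCC[C@]2(C)C(=O)OC)[C@H]3COC(C)(C)O3 | intermediate
19 | methyl (14S)-14,15-O-isopropylidene-14,15-dihydroxylabda-8(17),13(16)-dien-19-oate | C=C(CC[C@H]1C(=C)CC[C@@H]2[C@]1(C)CCC[C@]2(C)C(=O)OC)[C@H]3COC(C)(C)O3 | intermediate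
20 | methyl (14S)-14,15-dihydroxylabda-8(17),13(16)-dien-19-oate = methyl (1S,4aR,5S,8aR)-5-[(4S)-4,5-dihydroxy-3-methylidenepentyl]-1,4a-dimethyl-6-methylidenedecahydronaphthalene-1-carboxylate | C=C(CC[C@H]1C(=C)CC[C@@H]2[C@]1(C)CCC[C@]2(C)C(=O)OC)[C@H](O)CO | target

**Totals**
Total step count: 10. Longest linear sequence: 10 (steps 1–10; 4 and 10 are bought).

**Steps most likely to fail, each with a fallback**

Step 7 (key bicyclisation). The risks are lower ee because the tertiary alcohol and dioxolane compete for the Lewis acid, and an exo/endo mixture in the selenoxide elimination. The fallback puts the ring stereochemistry under auxiliary control and ends the cascade oxidatively. It sets out from bromide 9, which is alkylated with the dianion (LDA) of (1S,2R,5S)-8-phenylmenthyl acetoacetate F1, itself made from (+)-8-phenylmenthol and 2,2,6-trimethyl-4H-1,3-dioxin-4-one in xylene at 140 °C. This gives the 8-phenylmenthyl (6E,10E)-keto ester F2. Mn(OAc)3·2H2O/Cu(OAc)2·H2O with Yb(OTf)3 in CF3CH2OH at −5 °C then closes both rings by oxidative radical cyclisation. The aryl group of the auxiliary shields one face of the chelated radical, and Cu(II) oxidises the tertiary C-8 radical directly to the 8(17)-alkene, giving the bicyclic 8-phenylmenthyl keto ester F3. DMAP-catalysed transesterification with MeOH in toluene at 110 °C (through the acylketene) releases the auxiliary and comes back to the route at 15.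

Step 9 (deoxygenation of the hindered C-3 ketone next to the quaternary C-4). The tosylhydrazone may form slowly or reduce incompletely. The fallback sets out from 16. NaBH4 in MeOH at 0 °C gives methyl 3β,13-dihydroxy-14,15-O-isopropylidene-16-(trimethylsilyl)labd-8(17)-en-19-oate F4. 1,1'-Thiocarbonyldiimidazole with DMAP in toluene at 80 °C acylates only the secondary alcohol to give the 3β-imidazolyl thiocarbonate F5. Bu3SnH/AIBN in toluene at 90 °C removes the oxygen by Barton–McCombie deoxygenation and comes back at 18.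

Step 2 (kinetic ketone enolate alkylation). The risks are polyalkylation and enolate equilibration toward the α′-alkoxy position, which would cause epimerisation or β-elimination. The fallback sets out from ester 1. Claisen condensation with the lithium enolate of allyl acetate (LDA, THF, −78 °C) gives allyl 3-[(4R)-2,2-dimethyl-1,3-dioxolan-4-yl]-3-oxopropanoate F6. This soft enolate is C-alkylated with geranyl bromide 4 (K2CO3, acetone) to the geranylated allyl β-keto ester F7. Pd(PPh3)4/morpholine in THF at rt removes the allyl group, the β-keto acid decarboxylates, and the route is rejoined at ketone 5 without passing through 3.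

**Further compounds**
F1 | step 7 | (1S,2R,5S)-5-methyl-2-(2-phenylpropan-2-yl)cyclohexyl 3-oxobutanoate ((+)-8-phenylmenthyl acetoacetate) | CC(C)(c1ccccc1)[C@H]1CC[C@H](C)C[C@@H]1OC(=O)CC(C)=O
F2 | step 7 | (1S,2R,5S)-8-phenylmenthyl (6E,10E)-14-[(4R)-2,2-dimethyl-1,3-dioxolan-4-yl]-14-hydroxy-6,10-dimethyl-3-oxo-15-(trimethylsilyl)pentadeca-6,10-dienoate | CC(C)(c1ccccc1)[C@H]1CC[C@H](C)C[C@@H]1OC(=O)CC(=O)CC/C(C)=C/CC/C(C)=C/CCC(O)(C[Si](C)(C)C)[C@H]2COC(C)(C)O2
F3 | step 7 | (1S,2R,5S)-8-phenylmenthyl 13-hydroxy-14,15-O-isopropylidene-3-oxo-16-(trimethylsilyl)-19-norlabd-8(17)-en-18-oate | C[Si](C)(C)CC(O)(CC[C@H]1C(=C)CC[C@@H]2[C@]1(C)CCC(=O)[C@H]2C(=O)O[C@H]4C[C@@H](C)CC[C@@H]4C(C)(C)c5ccccc5)[C@H]3COC(C)(C)O3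
F4 | step 9 | methyl 3β,13-dihydroxy-14,15-O-isopropylidene-16-(trimethylsilyl)labd-8(17)-en-19-oate | C[Si](C)(C)CC(O)(CC[C@H]1C(=C)CC[C@@H]2[C@]1(C)CC[C@H](O)[C@]2(C)C(=O)OC)[C@H]3COC(C)(C)O3
F5 | step 9 | methyl 13-hydroxy-3β-[(1H-imidazol-1-ylcarbonothioyl)oxy]-14,15-O-isopropylidene-16-(trimethylsilyl)labd-8(17)-en-19-oate | C[Si](C)(C)CC(O)(CC[C@H]1C(=C)CC[C@@H]2[C@]1(C)CC[C@H](OC(=S)n4ccnc4)[C@]2(C)C(=O)OC)[C@H]3COC(C)(C)O3
F6 | step 2 | allyl 3-[(4R)-2,2-dimethyl-1,3-dioxolan-4-yl]-3-oxopropanoate | C=CCOC(=O)CC(=O)[C@H]1COC(C)(C)O1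
F7 | step 2 | allyl (4E)-2-{[(4R)-2,2-dimethyl-1,3-dioxolan-4-yl]carbonyl}-5,9-dimethyldeca-4,8-dienoate | C=CCOC(=O)C(C/C=C(\C)CCC=C(C)C)C(=O)[C@H]1COC(C)(C)O1
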